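**Retrosynthetic overview**

1. The C4a–C5 bond is made last, in a domino that closes the carbocycle, the 1,5-benzodioxepine and the γ-pyrone from an acyclic 1,3,5-triketone hung on a furanose (a masked 6-C-acyl-hexos-5-ulose).
2. Enabling feature: the pyrone ring O1–C2=C3–C4(=O)–C4a=C8a is a dehydrated 1,3,5-triketone, so C4a is the methylene between the C4 and C8a carbonyls, and C5, which carries the bridging aryl oxygen, is an aldehyde carbon in disguise. The catechol oxygen already bound to C7 lies 1,3-diaxial to C5 and can form the C5–O bond only cis.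
3. The triketone comes from a xylo-dialdose (aldehyde carbon = C8a) and the dianion of 6-(4-methoxyphenyl)hexane-2,4-dione, followed by oxidation.
4. The C7–O–C6' ether comes from SN2 inversion of diacetone-D-allose 3-triflate by the 6-OH of a 7-O-benzyl-6,7-dihydroxy-2-(2-phenylethyl)chromone; C6, C7 and C8 are C-2, C-3 and C-4 of D-glucose.
5. Ring order: aromatic chromone, then (on the furanose scaffold) carbocycle, dioxepine and γ-pyrone in one operation.

Key step: step 11

Remark: the target is taken as drawn, (5R,6S,7R,8S). Locants 2–8a refer to the tetrahydrochromone half and primed locants to the aromatic chromone; sugar C-1, C-2, C-3, C-4, C-5, C-6 become C5, C6, C7, C8, C8a, C4a.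

**Route**

Step 1
Reactants: 1 1-(2-hydroxy-4,5-dimethoxyphenyl)ethan-1-one; 2 ethyl 3-phenylpropanoate
Product: 4 6,7-dimethoxy-2-(2-phenylethyl)-4H-chromen-4-one, via 1,3-diketone 3 (not isolated)
Conditions: NaH (4 equiv), THF, reflux; then conc. HCl, AcOH, 90 °C
Reagents that add atoms: none
Why: Claisen condensation of the acetophenone enolate with the ester gives the 1,3-diketone, which should close to the chromone by acid cyclodehydration; no stereocentre is formed.

Step 2
Reactants: 4 6,7-dimethoxy-2-(2-phenylethyl)-4H-chromen-4-one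
Product: 5 6,7-dihydroxy-2-(2-phenylethyl)-4H-chromen-4-one
Conditions: BBr3 (4 equiv), CH2Cl2, −78 °C → rt; H2O
Reagents that add atoms: none
Why: Lewis-acid cleavage of both aryl methyl ethers by BBr3, to which the chromone and the phenylethyl chain are inert.

Step 3
Reactants: 5 6,7-dihydroxy-2-(2-phenylethyl)-4H-chromen-4-one
Product: 6 7-(benzyloxy)-6-hydroxy-2-(2-phenylethyl)-4H-chromen-4-one
Conditions: BnBr (1.05 equiv), K2CO3 (1.0 equiv), DMF, 0 °C → rt
Reagents that add atoms: benzyl bromide, BrCc1ccccc1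
Why: Williamson etherification should occur at the more acidic 7-OH (para to the pyrone carbonyl, a vinylogous acid) when only one equivalent of weak base is used, leaving the 6-OH free.

Step 4
Reactants: 7 pentane-2,4-dione; 8 4-methoxybenzyl chloride
Product: 9 6-(4-methoxyphenyl)hexane-2,4-dione
Conditions: NaH (1.05 equiv), THF, 0 °C; n-BuLi (1.05 equiv), 0 °C; then 8, 0 °C → rt; aq. HCl
Reagents that add atoms: none
Why: Hauser dianion alkylation, in which the terminal carbanion of the β-diketone dianion is alkylated by the benzylic chloride.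

Step 5
Reactants: 10 1,2:5,6-di-O-isopropylidene-α-D-allofuranose
Product: 11 1,2:5,6-di-O-isopropylidene-3-O-(trifluoromethanesulfonyl)-α-D-allofuranose
Conditions: Tf2O (1.3 equiv), pyridine, CH2Cl2, −20 → 0 °C
Reagents that add atoms: trifluoromethanesulfonic anhydride, O=S(=O)(OS(=O)(=O)C(F)(F)F)C(F)(F)F
Why: O-sulfonylation of the secondary alcohol with triflic anhydride leaves the C-3 (allo) configuration untouched and provides the leaving group for step 6.

Step 6
Reactants: 11 1,2:5,6-di-O-isopropylidene-3-O-(trifluoromethanesulfonyl)-α-D-allofuranose; 6 7-(benzyloxy)-6-hydroxy-2-(2-phenylethyl)-4H-chromen-4-one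
Product: 12 3-O-[7-(benzyloxy)-4-oxo-2-(2-phenylethyl)-4H-chromen-6-yl]-1,2:5,6-di-O-isopropylidene-α-D-glucofuranose
Conditions: 6 (1.2 equiv), Cs2CO3 (1.5 equiv), DMF, rt → 45 °C
Reagents that add atoms: none
Why: SN2 displacement of the secondary triflate by the caesium phenoxide (Williamson-type etherification), which enters on the convex β-face of the cis-fused bicycle, so C-3 is inverted from allo to gluco and becomes C7 with its aryl ether.

Step 7
Reactants: 12 3-O-[7-(benzyloxy)-4-oxo-2-(2-phenylethyl)-4H-chromen-6-yl]-1,2:5,6-di-O-isopropylidene-α-D-glucofuranose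
Product: 14 3-O-[7-(benzyloxy)-4-oxo-2-(2-phenylethyl)-4H-chromen-6-yl]-1,2-O-isopropylidene-α-D-xylo-pentodialdo-1,4-furanose, via 5,6-diol 13 (not isolated)
Conditions: H5IO6 (1.3 equiv), EtOAc, rt
Reagents that add atoms: none
Why: periodic acid hydrolyses the more labile terminal 5,6-acetonide and cleaves the released glycol (Malaprade reaction) in one pot, leaving the 1,2-acetonide, the aryl ethers and the C-4 configuration (future C8) intact.

Step 8
Reactants: 14 3-O-aryl-1,2-O-isopropylidene-α-D-xylo-pentodialdo-1,4-furanose (aryl as in 12); 9 6-(4-methoxyphenyl)hexane-2,4-dione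
Product: 15 3-O-[7-(benzyloxy)-4-oxo-2-(2-phenylethyl)-4H-chromen-6-yl]-6-deoxy-1,2-O-isopropylidene-6-C-[5-(4-methoxyphenyl)-3-oxopentanoyl]-hexofuranose (D-gluco/L-ido mixture at C-5)
Conditions: 9 (1.4 equiv), LiN(i-Pr)2 (2.9 equiv), THF, −78 → 0 °C; then 14, −78 °C; AcOH, −78 °C
Reagents that add atoms: none
Why: aldol addition of the terminal carbanion of the β-diketone dianion to the aldehyde at −78 °C should outrun proton transfer; the new carbinol forms as an epimer mixture that is erased in step 9.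

Step 9
Reactants: 15 δ-hydroxy-β-diketone (C-5 epimer mixture)
Product: 16 3-O-[7-(benzyloxy)-4-oxo-2-(2-phenylethyl)-4H-chromen-6-yl]-6-deoxy-1,2-O-isopropylidene-6-C-[5-(4-methoxyphenyl)-3-oxopentanoyl]-α-D-xylo-hexofuranos-5-ulose
Conditions: Dess–Martin periodinane (1.3 equiv), pyridine, CH2Cl2, 0 °C → rt
Reagents that add atoms: none
Why: Dess–Martin oxidation of the δ-hydroxy-β-diketone to the 1,3,5-triketone under buffered, nearly neutral conditions that should not epimerise the adjacent C-4 (future C8).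

Step 10
Reactants: 16 benzyl-protected 1,3,5-triketone
Product: 17 6-deoxy-3-O-[7-hydroxy-4-oxo-2-(2-phenylethyl)-4H-chromen-6-yl]-1,2-O-isopropylidene-6-C-[5-(4-methoxyphenyl)-3-oxopentanoyl]-α-D-xylo-hexofuranos-5-ulose
Conditions: H2 (1 atm), 10% Pd/C, EtOAc, rt
Reagents that add atoms: none
Why: hydrogenolysis of the aryl benzyl ether over palladium on carbon at 1 atm, conditions under which the chromone double bond, the enolised triketone and the acetal should not be reduced.

Step 11
Reactants: 17 phenolic 1,3,5-triketone on the 1,2-O-isopropylidene furanose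
Product: 20 (+)-4'-methoxyaquisinenone G, via reducing furanose 18 (not isolated), via bridged triketone 19 (not isolated)
Conditions: AcOH/H2O 4:1, ethylenediammonium diacetate (0.2 equiv), 0.005 M, 80 °C; evaporate; then TFA/CH2Cl2 1:4, 4 Å MS, 0 °C → rt
Reagents that add atoms: none
Why: Proposed new method: aqueous AcOH removes the 1,2-acetonide to give reducing sugar 18, a 6-C-acyl-hexos-5-ulose whose open form places the C5 aldehyde five atoms from C4a, the methylene between the C8a and C4 carbonyls; amine/acid-catalysed aldol (Knoevenagel) addition of C4a to C5 closes the carbocycle, loss of water gives a 2-acylcyclohexenone, the 7'-phenol held on the C7 oxygen adds to C5 (oxa-Michael) to close the dioxepine (19), and TFA finally dehydrates the 1,3,5-triketone to the γ-pyrone. The closest known reaction types are the aldol carbocyclisation of hexos-5-uloses (the ring-closing half of the Ferrier carbocyclisation), domino Knoevenagel/oxa-Michael reactions of 1,3-diketones, and the acid cyclodehydration of 1,3,5-triketones to 4-pyranones; their concatenation on a reducing sugar with a tethered phenol is untested. Modes of closure: carbocycle 6-(enolendo)-exo-trig, dioxepine 7-exo-trig conjugate addition, pyranone 6-exo-trig hemiketalisation followed by dehydration. The only new stereocentre, C5, is fixed by the tether, because the phenol anchored at C7 can reach C5 only on the face cis to the C7 oxygen (1,3-diaxial bridge) and the aldol and oxa-Michael steps stay reversible until the pyrone forms; C6, C7 and C8 are carried over from the sugar. The step needs C4a rather than C3 to attack (six- against eight-membered ring), the phenol rather than O6 or O8 to capture C5 (only the aryl bridge is unstrained), and carbocyclisation before any cyclodehydration of the α'-hydroxy-1,3-diketone to a 3(2H)-furanone, which is secured by O8 being held in the furanose hemiacetal and by running the first stage buffered before strong acid is added. Should the pyrone close first, its C4a is still the α-carbon of a vinylogous ester and C5–O bonds at this vinylogous benzylic position re-ionise in acid, so both orders should converge on 20.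

**Compound list**

1 | 1-(2-hydroxy-4,5-dimethoxyphenyl)ethan-1-one | CC(=O)c1cc(OC)c(OC)cc1O | starting material
2 | ethyl 3-phenylpropanoate | CCOC(=O)CCc1ccccc1 | starting material
3 | 1-(2-hydroxy-4,5-dimethoxyphenyl)-5-phenylpentane-1,3-dione | COc1cc(O)c(cc1OC)C(=O)CC(=O)CCc1ccccc1 | intermediate
4 | 6,7-dimethoxy-2-(2-phenylethyl)-4H-chromen-4-one | COc1cc2oc(CCc3ccccc3)cc(=O)c2cc1OC | intermediate
5 | 6,7-dihydroxy-2-(2-phenylethyl)-4H-chromen-4-one | Oc1cc2oc(CCc3ccccc3)cc(=O)c2cc1O | intermediate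
6 | 7-(benzyloxy)-6-hydroxy-2-(2-phenylethyl)-4H-chromen-4-one | O=c1cc(CCc2ccccc2)oc2cc(OCc3ccccc3)c(O)cc12 | intermediate
7 | pentane-2,4-dione | CC(=O)CC(C)=O | starting material
8 | 4-methoxybenzyl chloride | COc1ccc(CCl)cc1 | starting material
9 | 6-(4-methoxyphenyl)hexane-2,4-dione | CC(=O)CC(=O)CCc1ccc(OC)cc1 | intermediate
10 | 1,2:5,6-di-O-isopropylidene-α-D-allofuranose | O[C@H]1[C@H]2OC(C)(C)O[C@H]2O[C@@H]1[C@H]1COC(C)(C)O1 | starting material
11 | 1,2:5,6-di-O-isopropylidene-3-O-(trifluoromethanesulfonyl)-α-D-allofuranose | O=S(=O)(O[C@H]1[C@H]2OC(C)(C)O[C@H]2O[C@@H]1[C@H]1COC(C)(C)O1)C(F)(F)F | intermediate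
12 | 3-O-[7-(benzyloxy)-4-oxo-2-(2-phenylethyl)-4H-chromen-6-yl]-1,2:5,6-di-O-isopropylidene-α-D-glucofuranose | O=c1cc(CCc2ccccc2)oc2cc(OCc3ccccc3)c(O[C@@H]3[C@H]4OC(C)(C)O[C@H]4O[C@@H]3[C@H]3COC(C)(C)O3)cc12 | intermediate
13 | 3-O-[7-(benzyloxy)-4-oxo-2-(2-phenylethyl)-4H-chromen-6-yl]-1,2-O-isopropylidene-α-D-glucofuranose (5,6-diol) | O=c1cc(CCc2ccccc2)oc2cc(OCc3ccccc3)c(O[C@@H]3[C@H]4OC(C)(C)O[C@H]4O[C@@H]3[C@H](O)CO)cc12 | intermediate
14 | 3-O-[7-(benzyloxy)-4-oxo-2-(2-phenylethyl)-4H-chromen-6-yl]-1,2-O-isopropylidene-α-D-xylo-pentodialdo-1,4-furanose | O=c1cc(CCc2ccccc2)oc2cc(OCc3ccccc3)c(O[C@@H]3[C@H]4OC(C)(C)O[C@H]4O[C@@H]3C=O)cc12 | intermediate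
15 | δ-hydroxy-β-diketone: 3-O-aryl(OBn)-6-deoxy-1,2-O-isopropylidene-6-C-[5-(4-methoxyphenyl)-3-oxopentanoyl]-hexofuranose, C-5 epimer mixture | O=c1cc(CCc2ccccc2)oc2cc(OCc3ccccc3)c(O[C@@H]3[C@H]4OC(C)(C)O[C@H]4O[C@@H]3C(O)CC(=O)CC(=O)CCc3ccc(OC)cc3)cc12 | intermediate
16 | 1,3,5-triketone: 3-O-aryl(OBn)-6-deoxy-1,2-O-isopropylidene-6-C-[5-(4-methoxyphenyl)-3-oxopentanoyl]-α-D-xylo-hexofuranos-5-ulose | O=c1cc(CCc2ccccc2)oc2cc(OCc3ccccc3)c(O[C@@H]3[C@H]4OC(C)(C)O[C@H]4O[C@@H]3C(=O)CC(=O)CC(=O)CCc3ccc(OC)cc3)cc12 | intermediate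
17 | phenolic 1,3,5-triketone: 6-deoxy-3-O-[7-hydroxy-4-oxo-2-(2-phenylethyl)-4H-chromen-6-yl]-1,2-O-isopropylidene-6-C-[5-(4-methoxyphenyl)-3-oxopentanoyl]-α-D-xylo-hexofuranos-5-ulose | O=c1cc(CCc2ccccc2)oc2cc(O)c(O[C@@H]3[C@H]4OC(C)(C)O[C@H]4O[C@@H]3C(=O)CC(=O)CC(=O)CCc3ccc(OC)cc3)cc12 | intermediate
18 | reducing furanose: 6-deoxy-3-O-[7-hydroxy-4-oxo-2-(2-phenylethyl)-4H-chromen-6-yl]-6-C-[5-(4-methoxyphenyl)-3-oxopentanoyl]-D-xylo-hexofuranos-5-ulose, anomer mixture | O=c1cc(CCc2ccccc2)oc2cc(O)c(O[C@@H]3[C@@H](O)C(O)O[C@@H]3C(=O)CC(=O)CC(=O)CCc3ccc(OC)cc3)cc12 | intermediate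
19 | bridged triketone: cyclohexanone with C5–O-7' and C7–O-6' aryl bridge, 6,8-diol, and the 5-(4-methoxyphenyl)-3-oxopentanoyl chain at C4a (keto form drawn, enolised in solution) | COc1ccc(CCC(=O)CC(=O)C2C(=O)[C@@H](O)[C@@H]3Oc4cc5c(=O)cc(CCc6ccccc6)oc5cc4O[C@H]2[C@@H]3O)cc1 | intermediate
20 | (+)-4'-methoxyaquisinenone G: (5R,6S,7R,8S)-6,8-dihydroxy-2-[2-(4-methoxyphenyl)ethyl]-5,6,7,8-tetrahydrochromone whose C5 and C7 oxygens are O-7' and O-6' of 6,7-dihydroxy-2-(2-phenylethyl)chromone | COc1ccc(CCc2cc(=O)c3c(o2)[C@@H](O)[C@@H]2Oc4cc5c(=O)cc(CCc6ccccc6)oc5cc4O[C@H]3[C@@H]2O)cc1 | target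

**Step count and risks**

Total steps: 11. Longest linear sequence: 9 steps (1, 2, 3, 6, 7, 8, 9, 10, 11).

Steps most likely to fail:

1. Step 11. Cyclodehydration may outrun C–C bond formation: the α'-hydroxy-1,3-diketone can close to a 3(2H)-furanone, or the pyrone can form early and leave a poorly nucleophilic C4a. The ketone-flanked C8 may epimerise, the 2-acylcyclohexenone may aromatise by β-elimination, or water rather than the phenol may capture C5.
Fallback, from 16 to 20, with the events separated and the phenol kept benzylated so that only the C–C bond can form at first. Hot 80% aqueous AcOH cleaves the acetonide of 16 to the reducing 5-ulose benzyl ether F1. Piperidinium acetate in MeCN at rt effects the aldol carbocyclisation of the 5-ulose (C4a to C5, the known ring closure of the Ferrier carbocyclisation), and TFA/CH2Cl2 containing a little water then closes the γ-pyrone to give the 5-hydroxy-5,6,7,8-tetrahydrochromone benzyl ether F2 as a mixture of C5 epimers. Hydrogenolysis (H2, 10% Pd/C, EtOAc) gives the phenolic 5-hydroxy-tetrahydrochromone F3. Camphorsulfonic acid in MeCN over 4 Å MS ionises the C5 hydroxyl (both epimers converge) and the tethered phenol closes the dioxepine by dehydrative etherification, rejoining the route at 20.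

2. Step 6. The hindered, ortho-substituted phenoxide may act as a base, giving E2 elimination of the triflate to the 3,4-ene, or substitution may be too slow.
Fallback, from 6 to 12, with the polarity reversed and the sugar configuration retained. Phenol 6 is converted (Tf2O, pyridine) into 7-(benzyloxy)-4-oxo-2-(2-phenylethyl)-4H-chromen-6-yl trifluoromethanesulfonate F4. F4 is joined to the C-3 hydroxyl of commercial 1,2:5,6-di-O-isopropylidene-α-D-glucofuranose F5 by palladium-catalysed C–O cross-coupling (Pd2(dba)3, t-BuBrettPhos, Cs2CO3, toluene, 90 °C). The sugar C–O bond is not broken, so the gluco configuration is kept, and the route is rejoined at 12.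

3. Step 8. Proton transfer may compete with addition: the strongly basic dianion may epimerise C-4 of aldehyde 14, deprotonate the chromone 2-CH2, or attack the chromone.
Fallback, from 9 to 15, under Lewis-acid instead of basic conditions. Diketone 9 is silylated twice (Me3SiCl, Et3N; then LiN(i-Pr)2, Me3SiCl) to (Z)-1-(4-methoxyphenyl)-3,5-bis(trimethylsilyloxy)hexa-3,5-diene F6. F6 adds to aldehyde 14 at its terminal carbon in a vinylogous Mukaiyama aldol reaction (BF3·OEt2, CH2Cl2, −78 °C), and aqueous work-up gives 15.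

**Further compounds**

F1 | step 11 | 3-O-[7-(benzyloxy)-4-oxo-2-(2-phenylethyl)-4H-chromen-6-yl]-6-deoxy-6-C-[5-(4-methoxyphenyl)-3-oxopentanoyl]-D-xylo-hexofuranos-5-ulose (anomer mixture) | O=c1cc(CCc2ccccc2)oc2cc(OCc3ccccc3)c(O[C@@H]3[C@@H](O)C(O)O[C@@H]3C(=O)CC(=O)CC(=O)CCc3ccc(OC)cc3)cc12
F2 | step 11 | (6S,7R,8S)-7-{[7-(benzyloxy)-4-oxo-2-(2-phenylethyl)-4H-chromen-6-yl]oxy}-5,6,8-trihydroxy-2-[2-(4-methoxyphenyl)ethyl]-5,6,7,8-tetrahydro-4H-chromen-4-one (C5 epimer mixture) | COc1ccc(CCc2cc(=O)c3c(o2)[C@@H](O)[C@H](Oc2cc4c(=O)cc(CCc5ccccc5)oc4cc2OCc2ccccc2)[C@@H](O)C3O)cc1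
F3 | step 11 | (6S,7R,8S)-5,6,8-trihydroxy-7-{[7-hydroxy-4-oxo-2-(2-phenylethyl)-4H-chromen-6-yl]oxy}-2-[2-(4-methoxyphenyl)ethyl]-5,6,7,8-tetrahydro-4H-chromen-4-one (C5 epimer mixture) | COc1ccc(CCc2cc(=O)c3c(o2)[C@@H](O)[C@H](Oc2cc4c(=O)cc(CCc5ccccc5)oc4cc2O)[C@@H](O)C3O)cc1
F4 | step 6 | 7-(benzyloxy)-4-oxo-2-(2-phenylethyl)-4H-chromen-6-yl trifluoromethanesulfonate | O=c1cc(CCc2ccccc2)oc2cc(OCc3ccccc3)c(OS(=O)(=O)C(F)(F)F)cc12
F5 | step 6 | 1,2:5,6-di-O-isopropylidene-α-D-glucofuranose (commercial) | O[C@@H]1[C@H]2OC(C)(C)O[C@H]2O[C@@H]1[C@H]1COC(C)(C)O1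
F6 | step 8 | (Z)-1-(4-methoxyphenyl)-3,5-bis(trimethylsilyloxy)hexa-3,5-diene | C=C(O[Si](C)(C)C)/C=C(\O[Si](C)(C)C)CCc1ccc(OC)cc1
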